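**Remark on the chemistry:** carotenoid numbering is used (C1–C20 for the hydroxylated half, primed numbers for the other half; the ring oxygens bridge C5/C8 and C5'/C8'), and allene axes are described as Ra/Sa.

## Analysis of the target

The target 31 is the all-E C40 carotenoid (3R,5S,8S,5'R,8'S)-5,8:5',8'-diepoxy-5,8,5',8'-tetrahydro-β,β-caroten-3-ol. A heptaene (C9 to C9', four methyl branches) is capped at each end by a 2,5-dihydrofuran ring O–C5–C6=C7–C8, fused through C5–C6 to a gem-dimethylcyclohexane. There are five stereocentres: C3, C5 and C8 at one end, C5' and C8' at the other. At the hydroxylated end the C5 methyl is trans to the polyene across the dihydrofuran, and the C3 hydroxyl is cis to that methyl (trans to the ring oxygen). At the other end the C5' methyl and the polyene are cis, so the two ends differ in relative configuration at C5/C8 and no symmetry can be used. C8 and C8' are doubly allylic ether carbons attached to the heptaene: acid ionizes them to polyenyl cations and epimerizes them, and the polyene is sensitive to light, oxygen and acid. The feature that the route exploits is that each ring O–C5–C6=C7–C8 is the cycloisomer of an α-hydroxyallene C5(OH)–C6=C7=C8, in which the C8 stereocentre is stored as the axis C6=C7=C8. The hard part is to set each C8 relative to its C5 independently, without acid, and as late as possible.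

## Retrosynthetic reasoning

**31 to 28.** Both O–C8 bonds (O–C8 and O–C8') are cut at once, which opens both dihydrofuran rings to the bis(α-hydroxyallene) 28. This is preferred to cutting the chain first because it removes both acid-labile C8 centres and both heterocycles in one move, and replaces them by allene axes that survive olefination chemistry. The forward reaction must close two rings in the 5-endo mode and translate each axis into its C8 centre without ionization.

**28 to 23, 24 and 11.** The C11=C12 and C11'=C12' double bonds are cut. This gives the symmetric commercial C10 dialdehyde 24 and two C15 allenic phosphonium salts, 23 and 11, joined in two successive Wittig reactions through the C25 aldehyde 26. The cut is made here because the allene-bearing units then stay small and the only central piece is commercial.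

**23 to 22 and 11 to 10.** Each phosphonium salt comes from its primary dienylic alcohol, so the C15 allenic alcohols 22 and 10 carry all stereochemical information of the two halves.

**22 to 21 and 10 to 9.** Each allene is traced to a 5,6-epoxy-7-yne by SN2' delivery of hydride to C8 with retention of the C5–O bond. The two ends need opposite relations between the C5 oxygen and H8. The primed end (9 to 10) needs hydride on the face of the departing oxygen, which an oxygen-bound aluminium hydride provides. The hydroxylated end (21 to 22) needs hydride on the opposite face, which a palladium hydride provides after anti-SN2' oxidative addition. One type of precursor thus serves both relative configurations.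

**21 to 20 plus 3, and 9 to 8 plus 3.** The C8–C9 bond (sp–sp2) is cut, so that both halves use the same vinyl iodide 3 in a Sonogashira coupling with the terminal alkynyl epoxides 20 and 8.

**20 and 8 to 16 and 5.** The alkyne carbon C8 is removed (aldehydes 18 and 7) and the epoxides are traced to the allylic alcohols 16 and 5. A reagent-controlled titanium–tartrate epoxidation can then set C5 (and C5') with either sense, independent of the substrate. 5 comes from commercial β-cyclocitral 4.

**16 to 12.** The hydroxymethyl carbon is removed (enal 15, vinyl triflate 14) back to the ketone 13, and 13 to the commercial ketol 12 by inversion at the carbinol carbon. The target's C3 has the configuration opposite to that of 12, so the inverting esterification sets C3 and installs the protecting group in one step.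

**3 to 1.** The iodide is traced to commercial but-2-yn-1-ol 1 by syn hydrometalation and iodination.

## Alternatives that were turned down

**Alternative 1:** the textbook route. Both dihydrofurans are traced to 5,6-epoxides: the diepoxide A1 would be assembled by C15 + C10 + C15 Wittig chemistry and treated with acid (epoxide–furanoid rearrangement, twofold). It was turned down because the rearrangement passes through a cation delocalized from C6 over the polyene and planar at C8, so the C5 oxygen closes on either face and each end gives both C8 epimers (four diastereomers). The target needs methyl and chain cis at one end and trans at the other, which no common bias can deliver, and the acid keeps epimerizing the products. A1 needs the same two asymmetric epoxidations as the chosen route, so no steps are saved.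

**Alternative 2:** cut C11=C12 and C11'=C12' with the rings in place. Preformed furanoid C15 phosphonium salts such as A2 would be coupled with the C10 dialdehyde in a final double Wittig reaction. It was turned down for three reasons. Making A2 needs acid at a doubly allylic ether carbon. The ylide of A2 is a C11 carbanion vinylogous to the C8–O bond, so 1,4-elimination (ring opening) and proton shuffling at C8 threaten the stereocentre. And the real problem, a stereocontrolled synthesis of each dihydrofuran, is only moved earlier, with the labile centre then carried through several more steps.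

**Alternative 3:** ring contraction. Each dihydrofuran would come from a 3,6-dihydro-1,2-dioxine by extrusion of one oxygen. The bis-endoperoxide A3 would arise from twofold singlet-oxygen [4+2] addition to the s-cis C5=C6–C7=C8 termini of the fully conjugated polyene, followed by phosphine deoxygenation. It was turned down because the suprafacial cycloaddition fixes the C5/C8 relation, and contraction by SN2 at C8 (inversion) can then only give the methyl/chain cis series. The hydroxylated end of the target is trans. In addition, the primed diene has no stereocentre to direct the facial attack, and singlet oxygen would not distinguish the end dienes from the central polyene.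

Key step: step 21

## Route

Step 1
Reactants: 1 but-2-yn-1-ol
Product: 3 (E)-3-iodobut-2-en-1-ol, via alkenylzirconocene chloride 2 (not isolated)
Conditions: Cp2ZrCl2, iBu2AlH (2 equiv), THF, 0 °C to rt; then I2, −78 to 0 °C
Reagents that add atoms: iodine, `II`
Why: Hydrozirconation with Cp2Zr(H)Cl formed in the flask adds H and Zr syn across the alkyne with zirconium at the methyl-bearing carbon (the aluminated CH2O end is the bulkier one), and iodinolysis of the C–Zr bond with retention should give the E iodide.

Step 2
Reactants: 4 β-cyclocitral (2,6,6-trimethylcyclohex-1-ene-1-carbaldehyde)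
Product: 5 β-cyclogeraniol ((2,6,6-trimethylcyclohex-1-en-1-yl)methanol)
Conditions: NaBH4, MeOH, 0 °C
Reagents that add atoms: none
Why: 1,2-Reduction of a hindered enal by borohydride; no stereocentre is formed.

Step 3
Reactants: 5 β-cyclogeraniol
Product: 6 [(1R,6R)-2,2,6-trimethyl-7-oxabicyclo[4.1.0]heptan-1-yl]methanol
Conditions: Ti(OiPr)4 (0.2 equiv), D-(−)-diethyl tartrate (0.25 equiv), tBuOOH (2 equiv), 4 Å molecular sieves, CH2Cl2, −20 °C
Reagents that add atoms: tert-butyl hydroperoxide, `CC(C)(C)OO`
Why: Sharpless asymmetric epoxidation of a tetrasubstituted allylic alcohol; with the D-tartrate the oxygen should be delivered to the face that gives the (1R,6R) epoxide, which fixes C5' of the target as R.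

Step 4
Reactants: 6 [(1R,6R)-2,2,6-trimethyl-7-oxabicyclo[4.1.0]heptan-1-yl]methanol
Product: 7 (1S,6R)-2,2,6-trimethyl-7-oxabicyclo[4.1.0]heptane-1-carbaldehyde
Conditions: (nPr4N)RuO4 (5 mol%), N-methylmorpholine N-oxide, 4 Å molecular sieves, CH2Cl2, rt
Reagents that add atoms: none
Why: Ley–Griffith oxidation of a primary alcohol; the α-carbon is quaternary and cannot epimerize (the descriptor changes only because of CIP priorities).

Step 5
Reactants: 7 (1S,6R)-2,2,6-trimethyl-7-oxabicyclo[4.1.0]heptane-1-carbaldehyde
Product: 8 (1R,6R)-1-ethynyl-2,2,6-trimethyl-7-oxabicyclo[4.1.0]heptane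
Conditions: dimethyl (1-diazo-2-oxopropyl)phosphonate, K2CO3, MeOH, 0 °C to rt
Reagents that add atoms: dimethyl (1-diazo-2-oxopropyl)phosphonate, `COP(=O)(OC)C(=[N+]=[N-])C(C)=O`
Why: Ohira–Bestmann (Seyferth–Gilbert) homologation of a non-enolizable aldehyde to the terminal alkyne; the epoxide carbons are not touched.

Step 6
Reactants: 8 (1R,6R)-1-ethynyl-2,2,6-trimethyl-7-oxabicyclo[4.1.0]heptane; 3 (E)-3-iodobut-2-en-1-ol
Product: 9 (2E)-3-methyl-5-[(1R,6R)-2,2,6-trimethyl-7-oxabicyclo[4.1.0]heptan-1-yl]pent-2-en-4-yn-1-ol
Conditions: Pd(PPh3)4 (5 mol%), CuI (10 mol%), iPr2NH, THF, rt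
Reagents that add atoms: none
Why: Sonogashira coupling with retention of the alkene geometry; oxidative addition of zerovalent palladium to the vinyl iodide should be much faster than SN2' ionization of the fully substituted propargylic oxirane.

Step 7
Reactants: 9 (2E)-3-methyl-5-[(1R,6R)-2,2,6-trimethyl-7-oxabicyclo[4.1.0]heptan-1-yl]pent-2-en-4-yn-1-ol
Product: 10 (2E)-5-[(2R)-2-hydroxy-2,6,6-trimethylcyclohexylidene]-3-methylpenta-2,4-dien-1-ol with Ra allene axis (carotenoid descriptors 5'R,6'R)
Conditions: iBu2AlH (4 equiv), CH2Cl2, 0 °C; aqueous potassium sodium tartrate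
Reagents that add atoms: none
Why: SN2' hydride opening of a propargylic oxirane by an aluminium hydride bound to the oxirane oxygen: hydride should reach C8' on the face of the departing C6'–O bond (syn) while the C5'–O bond is kept, so the (5'R) epoxide gives the Ra allene with H8' on the hydroxyl face; this reaction type is established for allenic carotenoid end groups of this configuration.

Step 8
Reactants: 10 (2E)-5-[(2R)-2-hydroxy-2,6,6-trimethylcyclohexylidene]-3-methylpenta-2,4-dien-1-ol (Ra)
Product: 11 {(2E)-5-[(2R)-2-hydroxy-2,6,6-trimethylcyclohexylidene]-3-methylpenta-2,4-dien-1-yl}triphenylphosphonium bromide (Ra)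
Conditions: PPh3·HBr, MeOH, 0 °C to rt
Reagents that add atoms: triphenylphosphine hydrobromide, `[Br-].[PH+](c1ccccc1)(c1ccccc1)c1ccccc1`
Why: Standard formation of a polyenyl Wittig salt by substitution of the protonated primary dienylic alcohol; the tertiary α-allenic alcohol should not ionize because a C5' cation cannot conjugate with the orthogonal C7'=C8' π bond.

Step 9
Reactants: 12 (4R,6R)-4-hydroxy-2,2,6-trimethylcyclohexanone
Product: 13 (1S,5R)-3,3,5-trimethyl-4-oxocyclohexyl benzoate
Conditions: PhCO2H, PPh3, diisopropyl azodicarboxylate, THF, 0 °C to rt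
Reagents that add atoms: benzoic acid, `OC(=O)c1ccccc1`
Why: Mitsunobu esterification with SN2 inversion at the carbinol carbon turns the commercial ketol into the epimer needed for C3 of the target; the benzoate then serves as the protecting group.

Step 10
Reactants: 13 (1S,5R)-3,3,5-trimethyl-4-oxocyclohexyl benzoate
Product: 14 (1S)-3,5,5-trimethyl-4-(trifluoromethanesulfonyloxy)cyclohex-3-en-1-yl benzoate
Conditions: Tf2O, 2,6-di-tert-butyl-4-methylpyridine, CH2Cl2, 0 °C to rt
Reagents that add atoms: trifluoromethanesulfonic anhydride, `O=S(=O)(OS(=O)(=O)C(F)(F)F)C(F)(F)F`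
Why: Enol triflate formation under ester-compatible conditions; only one α-carbon bears hydrogen, so one regioisomer can form, and the methyl-bearing stereocentre is erased on purpose.

Step 11
Reactants: 14 (1S)-3,5,5-trimethyl-4-(trifluoromethanesulfonyloxy)cyclohex-3-en-1-yl benzoate
Product: 15 (1S)-4-formyl-3,5,5-trimethylcyclohex-3-en-1-yl benzoate
Conditions: Pd(PPh3)4 (5 mol%), CO (3 atm), Bu3SnH (slow addition), LiCl, THF, 50 °C
Reagents that add atoms: carbon monoxide, `[C-]#[O+]`
Why: Palladium-catalysed reductive carbonylation (formylation) of a vinyl triflate: oxidative addition, CO insertion and hydride transfer from tin; slow addition of the hydride should keep direct reduction low.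

Step 12
Reactants: 15 (1S)-4-formyl-3,5,5-trimethylcyclohex-3-en-1-yl benzoate
Product: 16 (1S)-4-(hydroxymethyl)-3,5,5-trimethylcyclohex-3-en-1-yl benzoate
Conditions: NaBH4, CeCl3·7H2O, MeOH, −20 °C
Reagents that add atoms: none
Why: Luche 1,2-reduction of the enal; the benzoate should survive at this temperature.

Step 13
Reactants: 16 (1S)-4-(hydroxymethyl)-3,5,5-trimethylcyclohex-3-en-1-yl benzoate
Product: 17 (1S,3R,6S)-6-(hydroxymethyl)-1,5,5-trimethyl-7-oxabicyclo[4.1.0]heptan-3-yl benzoate
Conditions: Ti(OiPr)4 (0.2 equiv), L-(+)-diethyl tartrate (0.25 equiv), tBuOOH (2 equiv), 4 Å molecular sieves, CH2Cl2, −20 °C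
Reagents that add atoms: tert-butyl hydroperoxide, `CC(C)(C)OO`
Why: Sharpless asymmetric epoxidation; the L-tartrate should deliver oxygen to the face opposite to that of step 3, which is also the face anti to the benzoate (matched case), setting C5 as S with the ring oxygen trans to the C3 oxygen.

Step 14
Reactants: 17 (1S,3R,6S)-6-(hydroxymethyl)-1,5,5-trimethyl-7-oxabicyclo[4.1.0]heptan-3-yl benzoate
Product: 18 (1S,3R,6R)-6-formyl-1,5,5-trimethyl-7-oxabicyclo[4.1.0]heptan-3-yl benzoate
Conditions: (nPr4N)RuO4 (5 mol%), N-methylmorpholine N-oxide, 4 Å molecular sieves, CH2Cl2, rt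
Reagents that add atoms: none
Why: Ley–Griffith oxidation; the α-carbon is quaternary, so no epimerization is possible (the descriptor change is a CIP effect).

Step 15
Reactants: 18 (1S,3R,6R)-6-formyl-1,5,5-trimethyl-7-oxabicyclo[4.1.0]heptan-3-yl benzoate
Product: 20 (1S,3R,6S)-6-ethynyl-1,5,5-trimethyl-7-oxabicyclo[4.1.0]heptan-3-ol, via alkynyl epoxide benzoate 19 (not isolated)
Conditions: dimethyl (1-diazo-2-oxopropyl)phosphonate, K2CO3, MeOH, 0 °C to rt; then kept at rt until the benzoate is consumed
Reagents that add atoms: dimethyl (1-diazo-2-oxopropyl)phosphonate, `COP(=O)(OC)C(=[N+]=[N-])C(C)=O`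
Why: Ohira–Bestmann homologation to the alkyne, followed in the same basic methanol by transesterification of the benzoate, which frees the C3 hydroxyl without touching a stereocentre.

Step 16
Reactants: 20 (1S,3R,6S)-6-ethynyl-1,5,5-trimethyl-7-oxabicyclo[4.1.0]heptan-3-ol; 3 (E)-3-iodobut-2-en-1-ol
Product: 21 (1S,3R,6S)-6-[(3E)-5-hydroxy-3-methylpent-3-en-1-yn-1-yl]-1,5,5-trimethyl-7-oxabicyclo[4.1.0]heptan-3-ol
Conditions: Pd(PPh3)4 (5 mol%), CuI (10 mol%), iPr2NH, THF, rt
Reagents that add atoms: none
Why: Sonogashira coupling as in step 6; free hydroxyl groups are tolerated and the E geometry of the iodide is retained.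

Step 17
Reactants: 21 (1S,3R,6S)-6-[(3E)-5-hydroxy-3-methylpent-3-en-1-yn-1-yl]-1,5,5-trimethyl-7-oxabicyclo[4.1.0]heptan-3-ol
Product: 22 (1R,3S)-4-[(3E)-5-hydroxy-3-methylpenta-1,3-dien-1-ylidene]-3,5,5-trimethylcyclohexane-1,3-diol with Ra allene axis (carotenoid descriptors 3R,5S,6R)
Conditions: Pd2(dba)3·CHCl3 (2.5 mol%), PBu3 (10 mol%), HCO2H (2 equiv), Et3N (2 equiv), THF, rt to 40 °C
Reagents that add atoms: none
Why: Palladium-catalysed formate hydrogenolysis of a propargylic C–O bond: zerovalent palladium opens the oxirane by anti-SN2' attack at C8, the allenylpalladium formate loses CO2, and reductive elimination puts hydrogen on C8 with retention, so hydride ends up anti to the departing oxygen; the (5S) epoxide should therefore give the Ra allene with H8 on the face opposite to the C5 hydroxyl, the relation complementary to that of step 7.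

Step 18
Reactants: 22 (1R,3S)-4-[(3E)-5-hydroxy-3-methylpenta-1,3-dien-1-ylidene]-3,5,5-trimethylcyclohexane-1,3-diol (Ra)
Product: 23 {(2E)-5-[(2S,4R)-2,4-dihydroxy-2,6,6-trimethylcyclohexylidene]-3-methylpenta-2,4-dien-1-yl}triphenylphosphonium bromide (Ra)
Conditions: PPh3·HBr, MeOH, 0 °C to rt
Reagents that add atoms: triphenylphosphine hydrobromide, `[Br-].[PH+](c1ccccc1)(c1ccccc1)c1ccccc1`
Why: As in step 8, only the primary dienylic alcohol is activated; the secondary and the tertiary α-allenic hydroxyl groups should stay unchanged.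

Step 19
Reactants: 11 {(2E)-5-[(2R)-2-hydroxy-2,6,6-trimethylcyclohexylidene]-3-methylpenta-2,4-dien-1-yl}triphenylphosphonium bromide (Ra); 24 (2E,4E,6E)-2,7-dimethylocta-2,4,6-trienedial
Product: 26 (2E,4E,6E,8E,10E)-13-[(2R)-2-hydroxy-2,6,6-trimethylcyclohexylidene]-2,7,11-trimethyltrideca-2,4,6,8,10,12-hexaenal (Ra), via phosphorus ylide 25 (not isolated)
Conditions: NaOMe (1.1 equiv), 24 (3 equiv), CH2Cl2/MeOH, −10 °C to rt, dark; then EtOAc/heptane, reflux, N2
Reagents that add atoms: none
Why: Wittig olefination of one formyl group of the symmetric dialdehyde used in excess; the semi-stabilized ylide gives an E/Z mixture at the new C11'=C12' bond, which thermal equilibration should convert to the E isomer, and the allene axis is not part of the reacting centre.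

Step 20
Reactants: 23 {(2E)-5-[(2S,4R)-2,4-dihydroxy-2,6,6-trimethylcyclohexylidene]-3-methylpenta-2,4-dien-1-yl}triphenylphosphonium bromide (Ra); 26 C25 allenic aldehyde
Product: 28 (3R,5S,6R,5'R,6'R)-6,7,6',7'-tetradehydro-5,6,5',6'-tetrahydro-β,β-carotene-3,5,5'-triol (all-E), via phosphorus ylide 27 (not isolated)
Conditions: NaOMe (1.2 equiv), CH2Cl2/MeOH, −10 °C to rt, dark; then EtOAc/heptane, reflux, N2
Reagents that add atoms: none
Why: Second Wittig olefination forms C11=C12 and completes the C40 skeleton; free hydroxyl groups are tolerated, and thermal equilibration should give the all-E polyene while both allene axes and C3, C5, C5' stay unchanged.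

Step 21
Reactants: 28 (3R,5S,6R,5'R,6'R)-6,7,6',7'-tetradehydro-5,6,5',6'-tetrahydro-β,β-carotene-3,5,5'-triol
Product: 31 (3R,5S,8S,5'R,8'S)-5,8:5',8'-diepoxy-5,8,5',8'-tetrahydro-β,β-caroten-3-ol (all-E), via primed-end monofuranoid 29 (not isolated), via unprimed-end monofuranoid 30 (not isolated)
Conditions: (Ph3P)AuNTf2 (5 mol% per allene), 2,6-di-tert-butylpyridine (10 mol%), THF, −20 to 0 °C, dark, argon; filtration through basic Al2O3
Reagents that add atoms: none
Why: Monovalent gold binds the C7=C8 (C7'=C8') π bond of each allene on the face away from the neighbouring tertiary hydroxyl, the C5 (C5') oxygen attacks C8 (C8') anti to the metal, and protodeauration of the resulting C7-vinylgold releases the 2,5-dihydrofuran and the catalyst. The closest known reaction type is the gold-catalysed cycloisomerization of α-hydroxyallenes to 2,5-dihydrofurans with axis-to-centre chirality transfer, used here twice in one molecule. Both rings close in the 5-endo-trig mode (O–C5–C6=C7–C8 and O–C5'–C6'=C7'–C8'). C8 and C8' are controlled by the allene axes alone: the oxygen enters in the plane of C5–C6–C7, so H8 and C9 keep their faces, and with both axes Ra the (5'R) end must give methyl and chain cis (8'S) while the (5S) end must give them trans (8S); C3, C5 and C5' are not touched. The step needs chemoselectivity for the two allenes over the heptaene and must avoid ionization at C8 to a polyenyl cation, which would erase the transfer; the intramolecular tertiary hydroxyl (fast 5-endo closure), the weakly Lewis-acidic phosphine-ligated catalyst, THF, low temperature and the hindered pyridine buffer are chosen to secure this. A carbocyclization of the vinylallene units would have to create a spiro quaternary C6 between C1 and C5 and should not compete, and the secondary C3 hydroxyl has no allene carbon within reach of a five- or six-membered closure. The two ring closures are independent, so the monofuranoids 29 and 30 form first and converge on 31.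

## Compound list

1 | but-2-yn-1-ol | `CC#CCO` | starting material
2 | diisobutylaluminium alkoxide of (E)-3-[chlorobis(cyclopentadienyl)zirconio]but-2-en-1-ol | `C/C(=C\CO[Al](CC(C)C)CC(C)C)[Zr](Cl)(C1C=CC=C1)C1C=CC=C1` | intermediate
3 | (E)-3-iodobut-2-en-1-ol | `C/C(I)=C\CO` | intermediate
4 | β-cyclocitral (2,6,6-trimethylcyclohex-1-ene-1-carbaldehyde) | `CC1=C(C=O)C(C)(C)CCC1` | starting material
5 | β-cyclogeraniol ((2,6,6-trimethylcyclohex-1-en-1-yl)methanol) | `CC1=C(CO)C(C)(C)CCC1` | intermediate
6 | [(1R,6R)-2,2,6-trimethyl-7-oxabicyclo[4.1.0]heptan-1-yl]methanol | `OC[C@@]12O[C@]1(C)CCCC2(C)C` | intermediate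
7 | (1S,6R)-2,2,6-trimethyl-7-oxabicyclo[4.1.0]heptane-1-carbaldehyde | `O=C[C@@]12O[C@]1(C)CCCC2(C)C` | intermediate
8 | (1R,6R)-1-ethynyl-2,2,6-trimethyl-7-oxabicyclo[4.1.0]heptane | `C#C[C@@]12O[C@]1(C)CCCC2(C)C` | intermediate
9 | (2E)-3-methyl-5-[(1R,6R)-2,2,6-trimethyl-7-oxabicyclo[4.1.0]heptan-1-yl]pent-2-en-4-yn-1-ol | `OC/C=C(C)/C#C[C@@]12O[C@]1(C)CCCC2(C)C` | intermediate
10 | (2E)-5-[(2R)-2-hydroxy-2,6,6-trimethylcyclohexylidene]-3-methylpenta-2,4-dien-1-ol, Ra allene axis (5'R,6'R) | `OC/C=C(C)/C([H])=[C@@]=C1C(C)(C)CCC[C@@]1(C)O` | intermediate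
11 | {(2E)-5-[(2R)-2-hydroxy-2,6,6-trimethylcyclohexylidene]-3-methylpenta-2,4-dien-1-yl}triphenylphosphonium bromide, Ra | `[Br-].C(/C=C(C)/C([H])=[C@@]=C1C(C)(C)CCC[C@@]1(C)O)[P+](c2ccccc2)(c3ccccc3)c4ccccc4` | intermediate
12 | (4R,6R)-4-hydroxy-2,2,6-trimethylcyclohexanone | `C[C@@H]1C[C@@H](O)CC(C)(C)C1=O` | starting material
13 | (1S,5R)-3,3,5-trimethyl-4-oxocyclohexyl benzoate | `C[C@@H]1C[C@H](OC(=O)c2ccccc2)CC(C)(C)C1=O` | intermediate
14 | (1S)-3,5,5-trimethyl-4-(trifluoromethanesulfonyloxy)cyclohex-3-en-1-yl benzoate | `CC1=C(OS(=O)(=O)C(F)(F)F)C(C)(C)C[C@@H](OC(=O)c2ccccc2)C1` | intermediate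
15 | (1S)-4-formyl-3,5,5-trimethylcyclohex-3-en-1-yl benzoate | `CC1=C(C=O)C(C)(C)C[C@@H](OC(=O)c2ccccc2)C1` | intermediate
16 | (1S)-4-(hydroxymethyl)-3,5,5-trimethylcyclohex-3-en-1-yl benzoate | `CC1=C(CO)C(C)(C)C[C@@H](OC(=O)c2ccccc2)C1` | intermediate
17 | (1S,3R,6S)-6-(hydroxymethyl)-1,5,5-trimethyl-7-oxabicyclo[4.1.0]heptan-3-yl benzoate | `OC[C@]12O[C@@]1(C)C[C@H](OC(=O)c3ccccc3)CC2(C)C` | intermediate
18 | (1S,3R,6R)-6-formyl-1,5,5-trimethyl-7-oxabicyclo[4.1.0]heptan-3-yl benzoate | `O=C[C@]12O[C@@]1(C)C[C@H](OC(=O)c3ccccc3)CC2(C)C` | intermediate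
19 | (1S,3R,6S)-6-ethynyl-1,5,5-trimethyl-7-oxabicyclo[4.1.0]heptan-3-yl benzoate | `C#C[C@]12O[C@@]1(C)C[C@H](OC(=O)c3ccccc3)CC2(C)C` | intermediate
20 | (1S,3R,6S)-6-ethynyl-1,5,5-trimethyl-7-oxabicyclo[4.1.0]heptan-3-ol | `C#C[C@]12O[C@@]1(C)C[C@H](O)CC2(C)C` | intermediate
21 | (1S,3R,6S)-6-[(3E)-5-hydroxy-3-methylpent-3-en-1-yn-1-yl]-1,5,5-trimethyl-7-oxabicyclo[4.1.0]heptan-3-ol | `OC/C=C(C)/C#C[C@]12O[C@@]1(C)C[C@H](O)CC2(C)C` | intermediate
22 | (1R,3S)-4-[(3E)-5-hydroxy-3-methylpenta-1,3-dien-1-ylidene]-3,5,5-trimethylcyclohexane-1,3-diol, Ra allene axis (3R,5S,6R) | `OC/C=C(C)/C([H])=[C@@]=C1C(C)(C)C[C@@H](O)C[C@]1(C)O` | intermediate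
23 | {(2E)-5-[(2S,4R)-2,4-dihydroxy-2,6,6-trimethylcyclohexylidene]-3-methylpenta-2,4-dien-1-yl}triphenylphosphonium bromide, Ra | `[Br-].C(/C=C(C)/C([H])=[C@@]=C1C(C)(C)C[C@@H](O)C[C@]1(C)O)[P+](c2ccccc2)(c3ccccc3)c4ccccc4` | intermediate
24 | (2E,4E,6E)-2,7-dimethylocta-2,4,6-trienedial | `O=C/C(C)=C/C=C/C=C(C)/C=O` | starting material
25 | phosphorus ylide of 11 | `[CH-](/C=C(C)/C([H])=[C@@]=C1C(C)(C)CCC[C@@]1(C)O)[P+](c2ccccc2)(c3ccccc3)c4ccccc4` | intermediate
26 | (2E,4E,6E,8E,10E)-13-[(2R)-2-hydroxy-2,6,6-trimethylcyclohexylidene]-2,7,11-trimethyltrideca-2,4,6,8,10,12-hexaenal, Ra (C25 allenic aldehyde) | `O=C/C(C)=C/C=C/C=C(C)/C=C/C=C(C)/C([H])=[C@@]=C1C(C)(C)CCC[C@@]1(C)O` | intermediate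
27 | phosphorus ylide of 23 | `[CH-](/C=C(C)/C([H])=[C@@]=C1C(C)(C)C[C@@H](O)C[C@]1(C)O)[P+](c2ccccc2)(c3ccccc3)c4ccccc4` | intermediate
28 | (3R,5S,6R,5'R,6'R)-6,7,6',7'-tetradehydro-5,6,5',6'-tetrahydro-β,β-carotene-3,5,5'-triol | `O[C@@]1(C)C[C@H](O)CC(C)(C)C1=[C@@]=C([H])/C(C)=C/C=C/C(C)=C/C=C/C=C(C)/C=C/C=C(C)/C([H])=[C@@]=C2C(C)(C)CCC[C@@]2(C)O` | intermediate
29 | (3R,5S,6R,5'R,8'S)-5',8'-epoxy-6,7-didehydro-5,6,5',8'-tetrahydro-β,β-carotene-3,5-diol | `O[C@@]1(C)C[C@H](O)CC(C)(C)C1=[C@@]=C([H])/C(C)=C/C=C/C(C)=C/C=C/C=C(C)/C=C/C=C(C)/[C@@H]2C=C3C(C)(C)CCC[C@@]3(C)O2` | intermediate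
30 | (3R,5S,8S,5'R,6'R)-5,8-epoxy-6',7'-didehydro-5,8,5',6'-tetrahydro-β,β-carotene-3,5'-diol | `O[C@]1(C)CCCC(C)(C)C1=[C@@]=C([H])/C(C)=C/C=C/C(C)=C/C=C/C=C(C)/C=C/C=C(C)/[C@@H]2C=C3C(C)(C)C[C@@H](O)C[C@]3(C)O2` | intermediate
31 | (3R,5S,8S,5'R,8'S)-5,8:5',8'-diepoxy-5,8,5',8'-tetrahydro-β,β-caroten-3-ol | `CC(/C=C/C=C(\C)[C@@H]1C=C2C(C)(C)CCC[C@@]2(C)O1)=C\C=C\C=C(C)\C=C\C=C(/C)[C@@H]1C=C2C(C)(C)C[C@@H](O)C[C@]2(C)O1` | target

## Step count and risks

Total step count: 21. Longest linear sequence: 12 steps (steps 9 to 18, then 20 and 21).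

Least certain steps:

**Step 21 (key step).** The process most likely to fail is loss of axis-to-centre fidelity. The C8 substituent is a heptaene, so the metal-bound allene (or the product ether, if any acid is present) can ionize to a polyenyl cation, and C8 or C8' then closes on both faces. Z/E drift of the polyene and a slow second ring closure are secondary concerns. The fallback splits the twofold closure and puts the first one on a less cation-stabilizing substrate. It sets out from 26: the same gold-catalysed cycloisomerization on the C25 stage, where the allene is conjugated to a polyenal, should give (2E,4E,6E,8E,10E)-2,7,11-trimethyl-12-[(2S,7aR)-4,4,7a-trimethyl-2,4,5,6,7,7a-hexahydro-1-benzofuran-2-yl]dodeca-2,4,6,8,10-pentaenal F1. Wittig reaction of F1 with ylide 27 (from 23, conditions of step 20) then gives 29, now isolated. A single cycloisomerization of 29 (conditions of step 21, or AgNO3 in aqueous acetone as a weaker π-acid) comes back to the route at 31.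

**Step 17.** The likely failures are slow oxidative addition at the fully substituted, hindered propargylic oxirane, and erosion of the anti course through equilibration of the allenylpalladium intermediate before hydride transfer, which would mix the two allene epimers. The fallback delivers carbon instead of hydrogen and uses the opposite (syn) mode, which leads to the same axis. It sets out from 20 and 3. Silylation of 3 (tBuMe2SiCl, imidazole) gives tert-butyl{[(2E)-3-iodobut-2-en-1-yl]oxy}dimethylsilane F2. Iodine–magnesium exchange (iPrMgCl·LiCl) gives the alkenylmagnesium chloride F3. Fe(acac)3-catalysed SN2' opening of the magnesium alkoxide of 20 by F3, a reaction type that places the carbon group syn to the oxirane oxygen, should give the silyl ether of the allenic triol F4. Bu4NF then comes back to the route at 22.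

**Step 18 (and in the same way step 8).** The risk is acid-induced premature ring closure or allylic ionization of the hydroxy-allene while the salt forms, which would give furanoid material without stereocontrol. The fallback avoids Brønsted acid and sets out from 22 (or 10). Appel bromination (CBr4, PPh3, −20 °C) of the primary dienylic alcohol gives the allylic bromide F5 from 22 (the allylic bromide F6 from 10). PPh3 in ethyl acetate then comes back to the route at 23 (at 11).

**Step 11.** The risk is direct reduction of the hindered vinylpalladium intermediate by the tin hydride before CO insertion (hydrodetriflation). The fallback sets out from 14 and installs the carbon at the alcohol oxidation level: Stille coupling with Bu3SnCH2OH (Pd(PPh3)4, LiCl, dioxane, 100 °C) comes back to the route at 16 and skips 15. No new compound arises (F0).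

## Further compounds

F1 | step 21 | (2E,4E,6E,8E,10E)-2,7,11-trimethyl-12-[(2S,7aR)-4,4,7a-trimethyl-2,4,5,6,7,7a-hexahydro-1-benzofuran-2-yl]dodeca-2,4,6,8,10-pentaenal | `O=C/C(C)=C/C=C/C=C(C)/C=C/C=C(C)/[C@@H]1C=C2C(C)(C)CCC[C@@]2(C)O1`
F2 | step 17 | tert-butyl{[(2E)-3-iodobut-2-en-1-yl]oxy}dimethylsilane | `C/C(I)=C\CO[Si](C)(C)C(C)(C)C`
F3 | step 17 | [(2E)-4-(tert-butyldimethylsilyloxy)but-2-en-2-yl]magnesium chloride | `C/C([Mg]Cl)=C\CO[Si](C)(C)C(C)(C)C`
F4 | step 17 | (1R,3S)-4-[(3E)-5-(tert-butyldimethylsilyloxy)-3-methylpenta-1,3-dien-1-ylidene]-3,5,5-trimethylcyclohexane-1,3-diol, Ra allene axis | `CC(C)(C)[Si](C)(C)OC/C=C(C)/C([H])=[C@@]=C1C(C)(C)C[C@@H](O)C[C@]1(C)O`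
F5 | step 18 | (1R,3S)-4-[(3E)-5-bromo-3-methylpenta-1,3-dien-1-ylidene]-3,5,5-trimethylcyclohexane-1,3-diol, Ra allene axis | `BrC/C=C(C)/C([H])=[C@@]=C1C(C)(C)C[C@@H](O)C[C@]1(C)O`
F6 | step 8 | (1R)-2-[(3E)-5-bromo-3-methylpenta-1,3-dien-1-ylidene]-1,3,3-trimethylcyclohexan-1-ol, Ra allene axis | `BrC/C=C(C)/C([H])=[C@@]=C1C(C)(C)CCC[C@@]1(C)O`
F0 | step 11 | none | none
A1 | alternative 1 | (3R,5S,6R,5'R,6'S)-5,6:5',6'-diepoxy-5,6,5',6'-tetrahydro-β,β-caroten-3-ol | `O[C@H]1C[C@]2(C)O[C@]2(/C=C/C(C)=C/C=C/C(C)=C/C=C/C=C(C)/C=C/C=C(C)/C=C/[C@@]34O[C@]3(C)CCCC4(C)C)C(C)(C)C1`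
A2 | alternative 2 | {(2E)-3-[(2S,6R,7aS)-6-hydroxy-4,4,7a-trimethyl-2,4,5,6,7,7a-hexahydro-1-benzofuran-2-yl]but-2-en-1-yl}triphenylphosphonium bromide | `[Br-].C(/C=C(C)/[C@@H]1C=C2C(C)(C)C[C@@H](O)C[C@]2(C)O1)[P+](c3ccccc3)(c4ccccc4)c5ccccc5`
A3 | alternative 3 | (3R,5S,8S,5'R,8'R)-5,8:5',8'-diepidioxy-5,8,5',8'-tetrahydro-β,β-caroten-3-ol | `[C@H]1(OO[C@]2(C)CCCC(C)(C)C2=C1)/C(C)=C/C=C/C(C)=C/C=C/C=C(C)/C=C/C=C(C)/[C@H]3OO[C@@]4(C)C[C@H](O)CC(C)(C)C4=C3`
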